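**Plan**
- Retrosynthesis: the three benzyl ethers and the C2=C3 unsaturation are removed first; then C3–C4 and C2–C3 of ring C are cut, which excises the aryl-bearing carbon C3 and leaves a ring-A-fused furanone and a ring-B aryldiazomethane.
- Enabling feature: C3, carrying ring B, lies between the oxygen-bound carbon C2 (attached to O1) and the carbonyl carbon C4. Ring C is thus a benzofuran-3(2H)-one enlarged by one benzylic carbon.
- Forward, ring A is bought. The furanone is closed by Friedel–Crafts acylation of an aryloxyacetic acid whose arm sits on the oxygen next to the methoxy carbon (that methoxy oxygen comes from a formyl group by Baeyer–Villiger oxidation), so only the 8-methoxy pattern can form.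
- The ring-B aldehyde becomes the diazoalkane via its tosylhydrazone. Ring expansion then builds ring C, DDQ introduces C2=C3, and hydrogenolysis frees the three phenols.
- Stereochemistry: the target has no stereocentre. C3 of the isoflavanone forms racemic and is erased by the dehydrogenation.

Key step: step 10

Remark: a para-selective phenol oxidation of a 2-hydroxy-4,6-dialkoxyaryl ketone would oxygenate the carbon that ends as C6, so the 8-oxygen is brought in through a formyl group. Diazoalkane 16 is handled only as a cold, titrated toluene solution.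

**Step 1**
Reactants: 1 2,4,6-trihydroxybenzaldehyde
Product: 2 2,4-bis(benzyloxy)-6-hydroxybenzaldehyde
Conditions: BnBr (2.05 equiv), K2CO3, DMF, 0 °C → rt
Reagents that add atoms: benzyl bromide, BrCc1ccccc1
Why: Williamson ether synthesis in which the para hydroxyl and one ortho hydroxyl are benzylated, while the remaining ortho hydroxyl, hydrogen-bonded to the formyl group, is the least nucleophilic and should stay free with two equivalents of halide.

**Step 2**
Reactants: 2 2,4-bis(benzyloxy)-6-hydroxybenzaldehyde; 3 methyl bromoacetate
Product: 4 methyl 2-[3,5-bis(benzyloxy)-2-formylphenoxy]acetate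
Conditions: K2CO3, DMF, rt → 40 °C
Reagents that add atoms: none
Why: Williamson alkylation of the chelated phenol by a reactive α-halo ester puts the future O1–C2–C4 unit on the oxygen that becomes the ring oxygen, and the mild carbonate base should not drive condensation of the new methylene with the hindered aldehyde.

**Step 3**
Reactants: 4 methyl 2-[3,5-bis(benzyloxy)-2-formylphenoxy]acetate
Product: 5 methyl 2-[3,5-bis(benzyloxy)-2-(formyloxy)phenoxy]acetate
Conditions: mCPBA, CH2Cl2, 0 °C → rt; aq. Na2SO3/NaHCO3 wash
Reagents that add atoms: meta-chloroperoxybenzoic acid, O=C(OO)c1cccc(Cl)c1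
Why: Baeyer–Villiger oxidation of a 2,4,6-trioxygenated benzaldehyde, in which the electron-rich aryl group migrates in preference to hydride, so the formyl carbon is replaced by oxygen on the carbon that becomes C8.

**Step 4**
Reactants: 5 methyl 2-[3,5-bis(benzyloxy)-2-(formyloxy)phenoxy]acetate
Product: 7 methyl 2-[3,5-bis(benzyloxy)-2-methoxyphenoxy]acetate, via phenol 6 (not isolated)
Conditions: K2CO3, MeOH, rt; then MeI, DMF co-solvent, rt → 40 °C
Reagents that add atoms: iodomethane, CI
Why: Formate methanolysis followed in the same flask by Williamson O-methylation of the phenoxide; methanol as solvent reopens any lactone formed by attack of the phenoxide on the neighbouring ester, so the methyl ether ester should be the only outcome.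

**Step 5**
Reactants: 7 methyl 2-[3,5-bis(benzyloxy)-2-methoxyphenoxy]acetate
Product: 8 2-[3,5-bis(benzyloxy)-2-methoxyphenoxy]acetic acid
Conditions: LiOH·H2O, THF/H2O, rt; then 1 M HCl to pH 3
Reagents that add atoms: lithium hydroxide (hydroxide oxygen), [Li+].[OH-]
Why: Saponification of an activated aryloxyacetic ester, to which benzyl and methyl aryl ethers are inert.

**Step 6**
Reactants: 8 2-[3,5-bis(benzyloxy)-2-methoxyphenoxy]acetic acid
Product: 10 4,6-bis(benzyloxy)-7-methoxybenzofuran-3(2H)-one, via mixed anhydride 9 (not isolated)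
Conditions: (CF3CO)2O, CH2Cl2, 0 °C → rt; aq. NaHCO3
Reagents that add atoms: none
Why: Intramolecular Friedel–Crafts acylation through the mixed trifluoroacetic anhydride, which can reach only the one unsubstituted carbon ortho to the oxyacetic arm (the other ortho carbon bears the methoxy group); that carbon is activated by an ortho and a para benzyloxy group, and the metal-free conditions should spare the benzyl ethers.

**Step 7**
Reactants: 11 3-hydroxy-4,5-dimethoxybenzaldehyde
Product: 12 3-(benzyloxy)-4,5-dimethoxybenzaldehyde
Conditions: BnBr, K2CO3, DMF, rt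
Reagents that add atoms: benzyl bromide, BrCc1ccccc1
Why: Williamson ether synthesis on the single free phenol, giving a protecting group that is removed together with those of ring A at the end.

**Step 8**
Reactants: 12 3-(benzyloxy)-4,5-dimethoxybenzaldehyde; 13 p-toluenesulfonyl hydrazide
Product: 14 (E)-N'-[3-(benzyloxy)-4,5-dimethoxybenzylidene]-4-methylbenzenesulfonohydrazide
Conditions: MeOH, rt → 50 °C, product crystallises
Reagents that add atoms: none
Why: Condensation of an aromatic aldehyde with a sulfonyl hydrazide to the N-tosylhydrazone, a storable crystalline precursor of the diazoalkane.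

**Step 9**
Reactants: 14 (E)-N'-[3-(benzyloxy)-4,5-dimethoxybenzylidene]-4-methylbenzenesulfonohydrazide
Product: 16 [3-(benzyloxy)-4,5-dimethoxyphenyl]diazomethane, via sodium salt 15 (not isolated)
Conditions: NaOMe (1.0 equiv), MeOH, rt, evaporate to dryness; then BnEt3NCl (5 mol%), toluene, 40 °C, dark; filter cold under argon, titrate, use at once
Reagents that add atoms: none
Why: Aprotic Bamford–Stevens reaction, in which the tosylhydrazone anion loses sulfinate on gentle warming under phase-transfer assistance; the twisted 4-methoxy group and the two meta oxygens leave the aryl group nearly electron-neutral, so the diazoalkane should be about as persistent as phenyldiazomethane.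

**Step 10**
Reactants: 10 4,6-bis(benzyloxy)-7-methoxybenzofuran-3(2H)-one; 16 [3-(benzyloxy)-4,5-dimethoxyphenyl]diazomethane
Product: 18 racemic 5,7-bis(benzyloxy)-3-[3-(benzyloxy)-4,5-dimethoxyphenyl]-8-methoxychroman-4-one, via diazonium alkoxide 17 (not isolated)
Conditions: Sc(OTf)3 (10 mol%), toluene/CH2Cl2, −78 → −20 °C, slow addition of 16 (1.5 equiv) in toluene
Reagents that add atoms: none
Why: Proposed new method: the nucleophilic carbon of 16 adds to the ketone of 10, activated by Sc(OTf)3 held between the carbonyl oxygen and the neighbouring 4-benzyloxy oxygen, to give the diazonium alkoxide 17, in which the oxymethylene carbon of the furanone shifts to the benzylic carbon as N2 leaves, forming the C2–C3 and C3–C4 bonds of 18. The closest known reaction type is the Sc(OTf)3-catalysed Buchner–Curtius–Schlotterbeck (Tiffeneau–Demjanov-type) one-carbon homologation of cycloalkanones with aryldiazomethanes to 2-arylcycloalkanones; it has not been shown on benzofuran-3(2H)-ones, whose carbonyl is a deactivated vinylogous ester. Ring C is not closed by a cyclisation but arises from the furanone by ring expansion from five to six members through this 1,2-alkyl shift. The new stereocentre C3 forms without control and 18 is racemic, which does not matter because C3 becomes sp2 in step 11. The step needs migration of the oxymethylene carbon and not of the aryl carbon C3a, and C-attack on the ketone instead of epoxide closure, O-benzylation of the enol or acid-induced dimerisation of 16: the ring-fused aryl carbon is flanked by two ortho substituents and cannot reach the bridged arrangement of an aryl shift, its migration would take the carbonyl out of conjugation with the trioxygenated ring, and benzo-fused ketones such as 1-tetralones and chroman-4-ones are expected to expand with diazoacetates by shift of the sp3 carbon, while the lone pair on O1 can support the migrating CH2; 10 is a ketone and not an enol, and slow addition of 16 at low temperature keeps its stationary concentration small.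

**Step 11**
Reactants: 18 racemic 5,7-bis(benzyloxy)-3-[3-(benzyloxy)-4,5-dimethoxyphenyl]-8-methoxychroman-4-one
Product: 19 5,7-bis(benzyloxy)-3-[3-(benzyloxy)-4,5-dimethoxyphenyl]-8-methoxy-4H-chromen-4-one
Conditions: DDQ (1.5 equiv), 1,4-dioxane, reflux
Reagents that add atoms: none
Why: DDQ dehydrogenation of an isoflavanone to the isoflavone (hydride abstraction from C2 next to O1, then loss of the C3 proton); no free phenol is present and benzyl and methyl aryl ethers should be oxidised far more slowly.

**Step 12**
Reactants: 19 5,7-bis(benzyloxy)-3-[3-(benzyloxy)-4,5-dimethoxyphenyl]-8-methoxy-4H-chromen-4-one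
Product: 20 isoirigenin, 5,7-dihydroxy-3-(3-hydroxy-4,5-dimethoxyphenyl)-8-methoxy-4H-chromen-4-one
Conditions: H2 (1 atm), Pd/C (10 wt% palladium on carbon), EtOAc/MeOH, rt, stopped after uptake of three equivalents
Reagents that add atoms: none
Why: Catalytic hydrogenolysis cleaves the three benzylic C–O bonds while the aryl methyl ethers are inert and the conjugated C2=C3 bond of the chromone is reduced much more slowly.

**Compound list**
1 | 2,4,6-trihydroxybenzaldehyde | O=Cc1c(O)cc(O)cc1O | starting material
2 | 2,4-bis(benzyloxy)-6-hydroxybenzaldehyde | O=Cc1c(O)cc(OCc2ccccc2)cc1OCc1ccccc1 | intermediate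
3 | methyl bromoacetate | COC(=O)CBr | starting material
4 | methyl 2-[3,5-bis(benzyloxy)-2-formylphenoxy]acetate | COC(=O)COc1cc(OCc2ccccc2)cc(OCc2ccccc2)c1C=O | intermediate
5 | methyl 2-[3,5-bis(benzyloxy)-2-(formyloxy)phenoxy]acetate | COC(=O)COc1cc(OCc2ccccc2)cc(OCc2ccccc2)c1OC=O | intermediate
6 | methyl 2-[3,5-bis(benzyloxy)-2-hydroxyphenoxy]acetate (phenol, formed as its potassium salt, not isolated) | COC(=O)COc1cc(OCc2ccccc2)cc(OCc2ccccc2)c1O | intermediate
7 | methyl 2-[3,5-bis(benzyloxy)-2-methoxyphenoxy]acetate | COC(=O)COc1cc(OCc2ccccc2)cc(OCc2ccccc2)c1OC | intermediate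
8 | 2-[3,5-bis(benzyloxy)-2-methoxyphenoxy]acetic acid | OC(=O)COc1cc(OCc2ccccc2)cc(OCc2ccccc2)c1OC | intermediate
9 | 2-[3,5-bis(benzyloxy)-2-methoxyphenoxy]acetic trifluoroacetic anhydride (mixed anhydride, not isolated) | O=C(COc1cc(OCc2ccccc2)cc(OCc2ccccc2)c1OC)OC(=O)C(F)(F)F | intermediate
10 | 4,6-bis(benzyloxy)-7-methoxybenzofuran-3(2H)-one | COc1c(OCc2ccccc2)cc(OCc2ccccc2)c2c1OCC2=O | intermediate
11 | 3-hydroxy-4,5-dimethoxybenzaldehyde | COc1cc(C=O)cc(O)c1OC | starting material
12 | 3-(benzyloxy)-4,5-dimethoxybenzaldehyde | COc1cc(C=O)cc(OCc2ccccc2)c1OC | intermediate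
13 | p-toluenesulfonyl hydrazide | Cc1ccc(S(=O)(=O)NN)cc1 | starting material
14 | (E)-N'-[3-(benzyloxy)-4,5-dimethoxybenzylidene]-4-methylbenzenesulfonohydrazide | COc1cc(/C=N/NS(=O)(=O)c2ccc(C)cc2)cc(OCc2ccccc2)c1OC | intermediate
15 | sodium salt of tosylhydrazone 14 (not isolated) | COc1cc(/C=N/[N-]S(=O)(=O)c2ccc(C)cc2)cc(OCc2ccccc2)c1OC.[Na+] | intermediate
16 | [3-(benzyloxy)-4,5-dimethoxyphenyl]diazomethane (toluene solution) | COc1cc(C=[N+]=[N-])cc(OCc2ccccc2)c1OC | intermediate
17 | 4,6-bis(benzyloxy)-3-{[3-(benzyloxy)-4,5-dimethoxyphenyl](diazonio)methyl}-7-methoxy-2,3-dihydrobenzofuran-3-olate (scandium-bound, diastereomer mixture, not isolated) | COc1c(OCc2ccccc2)cc(OCc2ccccc2)c2c1OCC2([O-])C([N+]#N)c1cc(OCc2ccccc2)c(OC)c(OC)c1 | intermediate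
18 | racemic 5,7-bis(benzyloxy)-3-[3-(benzyloxy)-4,5-dimethoxyphenyl]-8-methoxychroman-4-one | COc1c(OCc2ccccc2)cc(OCc2ccccc2)c2c1OCC(c1cc(OCc3ccccc3)c(OC)c(OC)c1)C2=O | intermediate
19 | 5,7-bis(benzyloxy)-3-[3-(benzyloxy)-4,5-dimethoxyphenyl]-8-methoxy-4H-chromen-4-one | COc1c(OCc2ccccc2)cc(OCc2ccccc2)c2c1occ(-c1cc(OCc3ccccc3)c(OC)c(OC)c1)c2=O | intermediate
20 | isoirigenin, 5,7-dihydroxy-3-(3-hydroxy-4,5-dimethoxyphenyl)-8-methoxy-4H-chromen-4-one | COc1cc(-c2coc3c(OC)c(O)cc(O)c3c2=O)cc(O)c1OC | target

**Count**
Total steps: 12. Longest linear sequence: 9 steps (steps 1–6, then 10–12, from compound 1); the ring-B branch (steps 7–9) joins at step 10.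

**Steps most likely to fail**

1. Step 10. The aryl carbon may shift instead of the oxymethylene carbon, addition to the deactivated carbonyl may be so slow that the diazoalkane is lost to acid-induced dimerisation, or the adduct may close to an epoxide. The fallback uses known chemistry and fixes the position of the inserted carbon by mechanism. It sets out from 10 and from 12 and comes back at 19, so step 11 is no longer needed.
   - Ketone 10 is silylated (TBSOTf, Et3N, CH2Cl2) to the silyl enol ether 4,6-bis(benzyloxy)-3-(tert-butyldimethylsilyloxy)-7-methoxybenzofuran F1.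
   - Dibromocarbene (CHBr3, KOtBu, hexane, −20 °C → rt) adds to the C2=C3 bond of F1. The cyclopropane opens with loss of bromide and of the silyl group, which should give 5,7-bis(benzyloxy)-3-bromo-8-methoxy-4H-chromen-4-one F2, with the new carbon necessarily between C2 and the carbonyl.
   - Aldehyde 12 is taken by Baeyer–Villiger oxidation and methanolysis (mCPBA; K2CO3, MeOH) to 3-(benzyloxy)-4,5-dimethoxyphenol F3.
   - F3 is converted with Tf2O and pyridine into 3-(benzyloxy)-4,5-dimethoxyphenyl trifluoromethanesulfonate F4.
   - Miyaura borylation of F4 (B2pin2, Pd(dppf)Cl2, KOAc, dioxane, 80 °C) gives 2-[3-(benzyloxy)-4,5-dimethoxyphenyl]-4,4,5,5-tetramethyl-1,3,2-dioxaborolane F5.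
   - Suzuki–Miyaura coupling of F2 with F5 (Pd(PPh3)4, K2CO3, dioxane/H2O, 80 °C) should give 19.

2. Step 9. The diazoalkane may be lost to azine and stilbene formation during its thermal release, the sulfinate elimination may stay incomplete, or basic salts may be carried into the Lewis-acid step. The fallback replaces base-induced elimination by oxidation of the free hydrazone; it sets out from 12 and comes back at 16.
   - Aldehyde 12 is added to excess N2H4·H2O in EtOH to give (E)-[3-(benzyloxy)-4,5-dimethoxybenzylidene]hydrazine F6.
   - F6 is oxidised at low temperature with activated MnO2 (MgSO4, CH2Cl2/toluene, 0 °C) or under Swern-type conditions ((COCl)2, DMSO, Et3N, −78 °C). Filtration should give a neutral, salt-free solution of 16.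

3. Step 6. Acid set free during the acylation may remove benzyl groups or shift them onto the electron-rich ring, or the five-membered closure may be sluggish. The fallback changes the electrophile from a protic mixed anhydride to an activated amide; it sets out from 7 and comes back at 10.
   - Ester 7 is aminolysed with dimethylamine (2 M in MeOH, rt) to 2-[3,5-bis(benzyloxy)-2-methoxyphenoxy]-N,N-dimethylacetamide F7.
   - F7 is closed in a Vilsmeier–Haack-type intramolecular reaction (POCl3, or Tf2O with 2-chloropyridine, CH2Cl2, 0 °C → rt) at the same single free ortho carbon. Hydrolysis with aqueous NaOAc should return 10.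

**Further compounds**
F1 | step 10 | 4,6-bis(benzyloxy)-3-(tert-butyldimethylsilyloxy)-7-methoxybenzofuran | COc1c(OCc2ccccc2)cc(OCc2ccccc2)c2c(O[Si](C)(C)C(C)(C)C)coc12
F2 | step 10 | 5,7-bis(benzyloxy)-3-bromo-8-methoxy-4H-chromen-4-one | COc1c(OCc2ccccc2)cc(OCc2ccccc2)c2c1occ(Br)c2=O
F3 | step 10 | 3-(benzyloxy)-4,5-dimethoxyphenol | COc1cc(O)cc(OCc2ccccc2)c1OC
F4 | step 10 | 3-(benzyloxy)-4,5-dimethoxyphenyl trifluoromethanesulfonate | COc1cc(OS(=O)(=O)C(F)(F)F)cc(OCc2ccccc2)c1OC
F5 | step 10 | 2-[3-(benzyloxy)-4,5-dimethoxyphenyl]-4,4,5,5-tetramethyl-1,3,2-dioxaborolane | COc1cc(B2OC(C)(C)C(C)(C)O2)cc(OCc2ccccc2)c1OC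
F6 | step 9 | (E)-[3-(benzyloxy)-4,5-dimethoxybenzylidene]hydrazine | COc1cc(/C=N/N)cc(OCc2ccccc2)c1OC
F7 | step 6 | 2-[3,5-bis(benzyloxy)-2-methoxyphenoxy]-N,N-dimethylacetamide | CN(C)C(=O)COc1cc(OCc2ccccc2)cc(OCc2ccccc2)c1OC
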